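## The problem

The target 29 is a (3S)-isoflavanone: a 5,7-dihydroxychroman-4-one (rings A and C) whose C3 carries ring B, a 2',4'-dihydroxyphenyl group with an (E)-7-hydroxy-3,7-dimethyloct-2-enyl chain on C3', between its two oxygens. Two things are asked of the skeleton. Ring C has to be closed between two electron-rich arenes through O1–C2, C3–C1' and C4–C4a, and the ten-carbon chain has to be placed on the most hindered carbon of ring B without moving its alkene or losing its geometry. C3 is the only stereocentre. It is benzylic and alpha to the C4 ketone, so it is lost through the enol or enolate, and through reversible opening of ring C, under any base; nothing else in the molecule can set it and it sets nothing in turn. It therefore has to come from a chiral catalyst late in the route, and every later operation has to be free of base. The fragile groups are the four phenols (one of them chelated to the ketone), the trisubstituted alkene, which cyclises onto the flanking C2' or C4' hydroxyl under strong acid, and the tertiary alcohol, which ionises under the same conditions. A short ring construction is possible because of ring A: O1 sits on C8a and the acyl carbon C4 on the neighbouring C4a, with the C5 oxygen directly beside C4a and the second oxygen at C7. This is the pattern in which a carboxylic acid is taken up across the triple bond of a 3,5-dioxygenated benzyne. Since C2 is an unsubstituted methylene, the atoms C2, C3, C4 and ring B amount to a 2-arylacrylic acid whose terminal carbon can accept O1.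

## Retrosynthesis

Abbreviations: MOM = methoxymethyl, TBS = tert-butyldimethylsilyl, TES = triethylsilyl.

**29 from 28 (five O–Si bonds).** The last cut removes five TBS groups from the (3S)-ketone 28. Silyl ethers are preferred over acetals or esters because fluoride in a weakly acidic medium cleaves them without enolising C3. Precursor 28 is no simpler in skeleton, but it is the form in which the stereocentre can be made and kept. The forward step must avoid base and strong acid.

**28 from 27 and 25 (the C3–H bond).** The stereocentre is cut at C3–H. Zerovalent palladium and a chiral phosphinooxazoline release the C3 enolate from the allyl enol carbonate 27, and the enolate is protonated on one face. Carbonate 27 comes from the racemic ketone 25 by O-acylation of its enolate. The neighbouring options are enantioselective reduction of an isoflavone or asymmetric arylation of a chromanone at C3. Both tie the stereocentre to the ring construction and to a crowded C3–C1' coupling. Protonation lets ring C be built racemic, so the precursor carries no stereochemical demand at all. The forward step needs facial discrimination, which the ortho-silyloxy group of ring B should supply.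

**25 from 24 and 23 (protecting-group exchange on four phenols).** The aryne step needs phenol protection that is inert to fluoride, which excludes aryl silyl ethers; MOM ethers qualify. Their removal needs protic acid, which is acceptable only while C3 is racemic. The four aryl MOM ethers of 23 are therefore cleaved to tetraphenol 24, and 24 is silylated to 25. The tertiary alcohol is a TBS ether from the start and is not exchanged.

**23 from 14 and 20 (C8a–O1, C4a–C4, O1–C2).** Ring C is cut at three bonds at once. This leaves the ring B 2-arylacrylic acid 14 and the silyl triflate 20, the precursor of 3,5-bis(methoxymethoxy)benzyne 21. The alternatives are Friedel–Crafts acylation of a phloroglucinol ether by an arylacetic acid followed by a separate one-carbon insertion at C2, or a late C3–C1' coupling. Both are longer and divide the molecule unevenly. The aryne cut gives two fragments of similar size, each a plain benzene derivative. The forward reaction must add the carboxylate to the aryne carbon remote from the neighbouring oxygen, transfer the acyl group from oxygen to carbon to give phenoxide 22 before the aryl anion is protonated, and close ring C by oxa-Michael addition.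

**14 from 13, 12 and 10 (C1'–C alpha and the methylene).** The acrylic acid is cut at the bond from ring B to the alpha-carbon. Aryllithium 11, made from 10 by ortho-lithiation, is acylated with diethyl oxalate to keto ester 12; a Wittig methylenation gives acrylate 13 and hydrolysis gives 14. Carbonylation of an acetophenone enol triflate was the neighbouring option. It would need the chain to be placed by C-alkylation of a dihydroxyacetophenone, which is poorly regioselective. The lithiation route fixes the position by symmetry, since the two free ortho positions of 10 are equivalent.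

**10 from 8 and 6 (C3'–C1'').** The chain is attached where the ring B carbon lies between two MOM ethers. This is the position that 1,3-bis(methoxymethoxy)benzene 8 lithiates first, giving 9. Alkylation with the allylic bromide 6 makes the bond at the primary carbon. Ether 8 is made from resorcinol 7 in one step.

**6 from 5, 4, 3 and 1 (the tertiary C–O bond).** The tertiary alcohol is cut back to the terminal alkene of geranyl acetate 1. The allylic acetate deactivates the 2,3-alkene, so Markovnikov hydration occurs at the 6,7-alkene and gives 3. Silylation (4), methanolysis (5) and bromination (6) follow.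

**20 from 18, 17, 16 and 15 (C–Si and C–Br).** The silyl group is placed by retro-Brook migration in the bromoaryl silyl ether 18, through lithium phenoxide 19, which is triflated. Bromide 17 comes from ortho-bromination of 3,5-bis(methoxymethoxy)phenol 16, and 16 from phloroglucinol 15.

## Roads not taken

**Alternative 1: Danheiser benzannulation to grow ring B on a chromone.**
- Cut: C1'–C2', C2'–C3' and C4'–C5' of ring B.
- Forward step: irradiation of the chromon-3-yl diazo enone A2 triggers a Wolff rearrangement. The ketene so formed adds across the siloxyalkyne A3, and the four-membered adduct reorganises by ring opening and six-electron closure to the isoflavone A1.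
- Merits: ring B is made with the chain between its two oxygens by construction. The two oxygens come out differentiated (free 2'-OH, silylated 4'-O). The step is convergent.
- Weak points: A1 is an isoflavone, so C3 is still trigonal. A conjugate reduction that spares the chain alkene and a separate enantioselective protonation are still owed. A2 hangs a diazo ketone on a chromone whose C2 is electrophilic and whose own chromophore absorbs the light. A3 has a methylene between alkyne and alkene that isomerises easily, and it is a multi-step target in itself.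
- Comparison: in regiochemical certainty for ring B this road equals the chosen plan, and it is better at telling the two ring B oxygens apart. That is of no use here because both end as free hydroxyls. The chosen plan sets against it that ring C arrives at the isoflavanone oxidation level in the ring-forming step and that both partners (14 and 20) are stable compounds.

**Alternative 2: ring B from an acetoacetate and an acrylate, aromatised late.**
- Cut: C1'–C6' and C3'–C4' of ring B.
- Forward step: with NaOMe the keto ester A5 adds to methyl acrylate A6, and its gamma-carbon then condenses with the new ester to give the cyclohexane-1,3-dione ester A4.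
- Merits: cheap feedstock, no cryogenic organometallic chemistry, the chain position is fixed by the order of bond formation, and the tertiary alcohol is carried unprotected.
- Weak points: A4 must be dehydrogenated to a resorcinol in the presence of an electron-rich alkene that the usual oxidants attack or cyclise. The ester carbon on C1' must then be homologated into the link to C3. Rings A and C and the stereocentre are untouched by the key step, so the route is long and linear.
- Comparison: this road is better in cost and in avoiding organolithium reagents. The chosen plan sets brevity against it: ring B is bought as resorcinol and reaches acid 14 in five steps.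

**Alternative 3: enantioconvergent nickel reductive acylation to close ring C.**
- Cut: C3–C4.
- Forward step: NiCl2(dme) (divalent nickel), a chiral bis(oxazoline) and manganese powder couple the aroyl chloride with the racemic benzylic chloride within A8. This closes ring C and sets C3 to give the persilylated ketone A7.
- Merits: ring closure and stereocentre in one step, no strong base near C3–H, and A7 needs only desilylation. The endgame is shorter than the five steps the chosen plan spends after its key step.
- Weak points: the ring-closing variant has not been shown and would have to be developed. The benzylic chloride of A8 sits on a 2,4-dioxygenated ring and beta to an aryloxy group, so ionisation and loss of the aryloxy group by beta-elimination from the benzylic nickel species are likely. The acid chloride is flanked by two ortho oxygens and must be made beside five silyl ethers. Assembling A8 costs the steps saved later.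
- Comparison: if its key step performed, this road would be better in step count and in handling the stereocentre. The chosen plan sets against it a ring formation of a known type, a C3 protonation known for the isoflavanone class, and a racemic checkpoint (23) before any chiral catalyst is used.

Key step: step 14

Assumption: with the enantiopure phosphinooxazoline and Meldrum's acid, the proton in step 18 is taken to arrive selectively on one face. In this ligand class the sense depends on the proton donor as well as on the ligand, so the ligand enantiomer that leads to (3S) would be fixed by a trial on 27.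

## Route

Step 1
Reactants: 1 geranyl acetate [(2E)-3,7-dimethylocta-2,6-dien-1-yl acetate]
Product: 3 (2E)-7-hydroxy-3,7-dimethyloct-2-en-1-yl acetate, via organomercurial acetate 2 (not isolated)
Conditions: Hg(OAc)2, THF–H2O (1:1), rt; then NaBH4, 3 M NaOH, 0 °C
Reagents that add atoms: water, O
Why: Markovnikov oxymercuration–demercuration; the 6,7-alkene is the more electron-rich because the allylic acetate deactivates the 2,3-alkene, so hydration is site-selective, the E-alkene is untouched and the mercury-bearing carbon ends as a methylene.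

Step 2
Reactants: 3 (2E)-7-hydroxy-3,7-dimethyloct-2-en-1-yl acetate
Product: 4 (2E)-7-(tert-butyldimethylsilyloxy)-3,7-dimethyloct-2-en-1-yl acetate
Conditions: TBSOTf, 2,6-lutidine, CH2Cl2, 0 °C → rt
Reagents that add atoms: tert-butyldimethylsilyl triflate, CC(C)(C)[Si](C)(C)OS(=O)(=O)C(F)(F)F
Why: Silyl triflate silylation of a tertiary alcohol; the tertiary TBS ether is chosen because it withstands organolithiums, hydroxide and fluoride in THF, and so can stay on until the last step.

Step 3
Reactants: 4 (2E)-7-(tert-butyldimethylsilyloxy)-3,7-dimethyloct-2-en-1-yl acetate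
Product: 5 (2E)-7-(tert-butyldimethylsilyloxy)-3,7-dimethyloct-2-en-1-ol
Conditions: K2CO3 (0.2 equiv), MeOH, rt
Reagents that add atoms: none
Why: Base-catalysed transesterification of a primary acetate with methanol; the hindered tertiary silyl ether is inert.

Step 4
Reactants: 5 (2E)-7-(tert-butyldimethylsilyloxy)-3,7-dimethyloct-2-en-1-ol
Product: 6 (2E)-1-bromo-7-(tert-butyldimethylsilyloxy)-3,7-dimethyloct-2-ene
Conditions: CBr4, PPh3, CH2Cl2, 0 °C; used without chromatography
Reagents that add atoms: carbon tetrabromide, BrC(Br)(Br)Br
Why: Appel reaction; neutral conditions spare the silyl ether, and displacement at the primary allylic carbon proceeds without allylic transposition and with the E-geometry kept.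

Step 5
Reactants: 7 resorcinol
Product: 8 1,3-bis(methoxymethoxy)benzene
Conditions: MOMCl, i-Pr2NEt, CH2Cl2, 0 °C → rt
Reagents that add atoms: chloromethyl methyl ether, COCCl
Why: O-alkylation of both phenols by the alpha-chloro ether (Williamson-type acetal formation).

Step 6
Reactants: 8 1,3-bis(methoxymethoxy)benzene; 6 (2E)-1-bromo-7-(tert-butyldimethylsilyloxy)-3,7-dimethyloct-2-ene
Product: 10 2-[(2E)-7-(tert-butyldimethylsilyloxy)-3,7-dimethyloct-2-en-1-yl]-1,3-bis(methoxymethoxy)benzene, via aryllithium 9 (not isolated)
Conditions: n-BuLi, THF, 0 °C → rt; CuI (10 mol %); then 6, −78 °C → rt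
Reagents that add atoms: none
Why: Directed ortho-metalation occurs at the carbon between the two MOM ethers, which direct cooperatively; copper-catalysed alkylation of the aryllithium takes place at the primary carbon of the allylic bromide, so the chain arrives untransposed and E.

Step 7
Reactants: 10 2-[(2E)-7-(tert-butyldimethylsilyloxy)-3,7-dimethyloct-2-en-1-yl]-1,3-bis(methoxymethoxy)benzene
Product: 12 ethyl 2-{3-[(2E)-7-(tert-butyldimethylsilyloxy)-3,7-dimethyloct-2-en-1-yl]-2,4-bis(methoxymethoxy)phenyl}-2-oxoacetate, via aryllithium 11 (not isolated)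
Conditions: n-BuLi, TMEDA, THF, −20 → 0 °C; transfer into (CO2Et)2 (3 equiv), THF, −78 °C; aq. NH4Cl
Reagents that add atoms: diethyl oxalate, CCOC(=O)C(=O)OCC
Why: Second directed ortho-metalation beside a MOM ether, where the two open ortho positions are equivalent by symmetry; inverse addition to excess diethyl oxalate stops at the keto ester because the tetrahedral adduct persists at −78 °C.

Step 8
Reactants: 12 ethyl 2-{3-[(2E)-7-(tert-butyldimethylsilyloxy)-3,7-dimethyloct-2-en-1-yl]-2,4-bis(methoxymethoxy)phenyl}-2-oxoacetate
Product: 13 ethyl 2-{3-[(2E)-7-(tert-butyldimethylsilyloxy)-3,7-dimethyloct-2-en-1-yl]-2,4-bis(methoxymethoxy)phenyl}prop-2-enoate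
Conditions: Ph3PCH3Br, KOt-Bu, THF, 0 °C; then 12, 0 °C → rt
Reagents that add atoms: methyltriphenylphosphonium bromide, C[P+](c1ccccc1)(c1ccccc1)c1ccccc1.[Br-]
Why: Wittig methylenation of an aryl glyoxylate; the ketone is activated by the adjacent ester and cannot enolise, and the ester does not react with the ylide.

Step 9
Reactants: 13 ethyl 2-{3-[(2E)-7-(tert-butyldimethylsilyloxy)-3,7-dimethyloct-2-en-1-yl]-2,4-bis(methoxymethoxy)phenyl}prop-2-enoate
Product: 14 2-{3-[(2E)-7-(tert-butyldimethylsilyloxy)-3,7-dimethyloct-2-en-1-yl]-2,4-bis(methoxymethoxy)phenyl}prop-2-enoic acid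
Conditions: LiOH·H2O, THF–H2O, rt; then 1 M HCl to pH 4, 0 °C
Reagents that add atoms: lithium hydroxide, [Li+].[OH-]
Why: Saponification; hydroxide attacks the ester carbonyl faster than the hindered 2-aryl acrylate terminus, MOM and tertiary silyl ethers are stable to base, and cold acidification to pH 4 spares the acetals.

Step 10
Reactants: 15 phloroglucinol
Product: 16 3,5-bis(methoxymethoxy)phenol
Conditions: MOMCl (2.1 equiv), i-Pr2NEt, DMF, 0 °C → rt; chromatography
Reagents that add atoms: chloromethyl methyl ether, COCCl
Why: Statistical O-alkylation of a threefold symmetric triol; symmetry allows only one bis-ether, which should be separable from the mono- and tris-ethers.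

Step 11
Reactants: 16 3,5-bis(methoxymethoxy)phenol
Product: 17 2-bromo-3,5-bis(methoxymethoxy)phenol
Conditions: NBS (1.0 equiv), CH2Cl2, −78 °C
Reagents that add atoms: N-bromosuccinimide, O=C1CCC(=O)N1Br
Why: Electrophilic aromatic bromination; at low temperature in a non-polar solvent the reagent is delivered beside the free hydroxyl, the two ortho positions are equivalent, the para position is shielded by two MOM ethers, and one equivalent limits double bromination.

Step 12
Reactants: 17 2-bromo-3,5-bis(methoxymethoxy)phenol
Product: 18 [2-bromo-3,5-bis(methoxymethoxy)phenoxy]trimethylsilane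
Conditions: (Me3Si)2NH, THF, 65 °C; concentrate, use crude
Reagents that add atoms: hexamethyldisilazane, C[Si](C)(C)N[Si](C)(C)C
Why: O-silylation of a phenol by hexamethyldisilazane, with ammonia as the only by-product, so the silyl ether can be used without purification.

Step 13
Reactants: 18 [2-bromo-3,5-bis(methoxymethoxy)phenoxy]trimethylsilane
Product: 20 3,5-bis(methoxymethoxy)-2-(trimethylsilyl)phenyl trifluoromethanesulfonate, via lithium phenoxide 19 (not isolated)
Conditions: n-BuLi, THF, −78 °C; then Tf2O, −78 °C
Reagents that add atoms: trifluoromethanesulfonic anhydride, O=S(=O)(OS(=O)(=O)C(F)(F)F)C(F)(F)F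
Why: Bromine–lithium exchange is followed by retro-Brook migration of silicon from oxygen to the carbon that carried bromine; the lithium phenoxide is triflated in the same flask, and the exchange is faster than MOM-directed lithiation at this temperature.

Step 14
Reactants: 14 2-{3-[(2E)-7-(tert-butyldimethylsilyloxy)-3,7-dimethyloct-2-en-1-yl]-2,4-bis(methoxymethoxy)phenyl}prop-2-enoic acid; 20 3,5-bis(methoxymethoxy)-2-(trimethylsilyl)phenyl trifluoromethanesulfonate
Product: 23 rac-3-{3-[(2E)-7-(tert-butyldimethylsilyloxy)-3,7-dimethyloct-2-en-1-yl]-2,4-bis(methoxymethoxy)phenyl}-5,7-bis(methoxymethoxy)chroman-4-one, via aryne 21 (not isolated), via cesium acylphenoxide 22 (not isolated)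
Conditions: 20 (1.5 equiv), CsF (4 equiv), BHT (cat.), THF (dilute), 125 °C, sealed tube
Reagents that add atoms: none
Why: This is the known fluoride-induced insertion of an aryne into the C–O bond of a carboxylic acid, which with acrylic acids continues to chroman-4-ones. CsF removes the silyl group of 20 with loss of triflate to give aryne 21 and converts 14 into its cesium carboxylate. The carboxylate oxygen adds to the aryne carbon remote from the neighbouring methoxymethoxy group, because that group withdraws inductively and distorts the triple bond so that negative charge develops best on the carbon beside it; this puts O1 on C8a and the aryl anion on C4a, next to the future C5 oxygen. The anion attacks the ester carbonyl just created through a four-membered alkoxide, which opens to the ortho-acyl phenoxide 22, a net acyl shift from oxygen to carbon that forms C4a–C4. Ring C then closes by 6-endo-trig oxa-Michael addition of the phenoxide to the terminal carbon of the 2-aryl enone, forming O1–C2; the C3 enolate is protonated without facial control, so 23 is racemic and no stereocentre is set on purpose. The step needs regioselective addition to 21, secured by the oxygen beside the triple bond, and acyl transfer faster than protonation of the aryl anion, favoured by the high temperature and by the absence of any O–H other than the acid itself. MOM ethers and the tertiary silyl ether are inert to CsF in THF, no allyl ether sits beside the aryne, and dilution with a trace of radical inhibitor guards the acrylic acid against thermal oligomerisation.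

Step 15
Reactants: 23 rac-3-{3-[(2E)-7-(tert-butyldimethylsilyloxy)-3,7-dimethyloct-2-en-1-yl]-2,4-bis(methoxymethoxy)phenyl}-5,7-bis(methoxymethoxy)chroman-4-one
Product: 24 rac-3-{3-[(2E)-7-(tert-butyldimethylsilyloxy)-3,7-dimethyloct-2-en-1-yl]-2,4-dihydroxyphenyl}-5,7-dihydroxychroman-4-one
Conditions: 3 M aq. HCl, MeOH–THF, rt
Reagents that add atoms: none
Why: Acid-catalysed solvolysis of aryl MOM acetals, with the C5 ether beside the carbonyl expected to go first; the hindered tertiary silyl ether solvolyses far more slowly, enolisation is harmless at the racemic stage, and any material that loses the tertiary silyl group is silylated again in step 16.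

Step 16
Reactants: 24 rac-3-{3-[(2E)-7-(tert-butyldimethylsilyloxy)-3,7-dimethyloct-2-en-1-yl]-2,4-dihydroxyphenyl}-5,7-dihydroxychroman-4-one
Product: 25 rac-5,7-bis(tert-butyldimethylsilyloxy)-3-{2,4-bis(tert-butyldimethylsilyloxy)-3-[(2E)-7-(tert-butyldimethylsilyloxy)-3,7-dimethyloct-2-en-1-yl]phenyl}chroman-4-one
Conditions: TBSOTf (6 equiv), 2,6-lutidine, CH2Cl2, −78 → 0 °C
Reagents that add atoms: tert-butyldimethylsilyl triflate, CC(C)(C)[Si](C)(C)OS(=O)(=O)C(F)(F)F
Why: Silyl triflate silylation; the triflate is needed for the chelated C5 hydroxyl, which resists the silyl chloride, and the weak base and low temperature keep the ketone from forming a silyl enol ether.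

Step 17
Reactants: 25 rac-5,7-bis(tert-butyldimethylsilyloxy)-3-{2,4-bis(tert-butyldimethylsilyloxy)-3-[(2E)-7-(tert-butyldimethylsilyloxy)-3,7-dimethyloct-2-en-1-yl]phenyl}chroman-4-one
Product: 27 allyl 5,7-bis(tert-butyldimethylsilyloxy)-3-{2,4-bis(tert-butyldimethylsilyloxy)-3-[(2E)-7-(tert-butyldimethylsilyloxy)-3,7-dimethyloct-2-en-1-yl]phenyl}-2H-chromen-4-yl carbonate, via potassium enolate 26 (not isolated)
Conditions: KN(SiMe3)2, THF, −78 °C; then allyl chloroformate, −78 °C
Reagents that add atoms: allyl chloroformate, C=CCOC(Cl)=O
Why: O-acylation of a potassium enolate by a chloroformate, favoured by the hard electrophile and by the crowded, fully substituted C3; the stereocentre is erased on purpose, and the low temperature holds back silyl migration from the C5 oxygen and opening of ring C by beta-elimination.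

Step 18
Reactants: 27 allyl 5,7-bis(tert-butyldimethylsilyloxy)-3-{2,4-bis(tert-butyldimethylsilyloxy)-3-[(2E)-7-(tert-butyldimethylsilyloxy)-3,7-dimethyloct-2-en-1-yl]phenyl}-2H-chromen-4-yl carbonate
Product: 28 (3S)-5,7-bis(tert-butyldimethylsilyloxy)-3-{2,4-bis(tert-butyldimethylsilyloxy)-3-[(2E)-7-(tert-butyldimethylsilyloxy)-3,7-dimethyloct-2-en-1-yl]phenyl}chroman-4-one
Conditions: Pd2(dba)3 (5 mol %), t-Bu-PHOX (12.5 mol %, whichever enantiomer leads to the 3S ketone), Meldrum's acid (2.5 equiv), 1,4-dioxane, 25–40 °C
Reagents that add atoms: none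
Why: Palladium-catalysed decarboxylative enantioselective protonation, a reaction known for allyl enol carbonates and for isoflavanone-type 2-aryl ketones; zerovalent palladium ionises the allyl carbonate, loss of CO2 leaves a ligand-bound palladium enolate, and Meldrum's acid delivers the proton to one face of C3 and takes up the allyl group, so the stereocentre is set by the ligand, helped by the ortho-silyloxy group of ring B, under conditions too weakly basic to racemise the product.

Step 19
Reactants: 28 (3S)-5,7-bis(tert-butyldimethylsilyloxy)-3-{2,4-bis(tert-butyldimethylsilyloxy)-3-[(2E)-7-(tert-butyldimethylsilyloxy)-3,7-dimethyloct-2-en-1-yl]phenyl}chroman-4-one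
Product: 29 (3S)-5,7-dihydroxy-3-{2,4-dihydroxy-3-[(2E)-7-hydroxy-3,7-dimethyloct-2-en-1-yl]phenyl}chroman-4-one
Conditions: 48% aq. HF, MeCN–THF, 0 °C → rt, polypropylene vessel
Reagents that add atoms: none
Why: Fluoride-driven Si–O cleavage in a weakly acidic medium; no base is present, so C3 should not enolise, the reagent is strong enough for the tertiary silyl ether, and the temperature and acidity are too low to cyclise a phenol onto the alkene.

## Compound list

1 | geranyl acetate, (2E)-3,7-dimethylocta-2,6-dien-1-yl acetate | C/C(=C\COC(C)=O)CCC=C(C)C | starting material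
2 | (2E)-6-(acetoxymercurio)-7-hydroxy-3,7-dimethyloct-2-en-1-yl acetate, racemic at C6 | C/C(=C\COC(C)=O)CCC([Hg]OC(C)=O)C(C)(C)O | intermediate
3 | (2E)-7-hydroxy-3,7-dimethyloct-2-en-1-yl acetate | C/C(=C\COC(C)=O)CCCC(C)(C)O | intermediate
4 | (2E)-7-(tert-butyldimethylsilyloxy)-3,7-dimethyloct-2-en-1-yl acetate | C/C(=C\COC(C)=O)CCCC(C)(C)O[Si](C)(C)C(C)(C)C | intermediate
5 | (2E)-7-(tert-butyldimethylsilyloxy)-3,7-dimethyloct-2-en-1-ol | C/C(=C\CO)CCCC(C)(C)O[Si](C)(C)C(C)(C)C | intermediate
6 | (2E)-1-bromo-7-(tert-butyldimethylsilyloxy)-3,7-dimethyloct-2-ene | C/C(=C\CBr)CCCC(C)(C)O[Si](C)(C)C(C)(C)C | intermediate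
7 | resorcinol | Oc1cccc(O)c1 | starting material
8 | 1,3-bis(methoxymethoxy)benzene | COCOc1cccc(OCOC)c1 | intermediate
9 | [2,6-bis(methoxymethoxy)phenyl]lithium | [Li]c1c(OCOC)cccc1OCOC | intermediate
10 | 2-[(2E)-7-(tert-butyldimethylsilyloxy)-3,7-dimethyloct-2-en-1-yl]-1,3-bis(methoxymethoxy)benzene | C/C(=C\Cc1c(OCOC)cccc1OCOC)CCCC(C)(C)O[Si](C)(C)C(C)(C)C | intermediate
11 | {3-[(2E)-7-(tert-butyldimethylsilyloxy)-3,7-dimethyloct-2-en-1-yl]-2,4-bis(methoxymethoxy)phenyl}lithium | C/C(=C\Cc1c(OCOC)ccc([Li])c1OCOC)CCCC(C)(C)O[Si](C)(C)C(C)(C)C | intermediate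
12 | ethyl 2-{3-[(2E)-7-(tert-butyldimethylsilyloxy)-3,7-dimethyloct-2-en-1-yl]-2,4-bis(methoxymethoxy)phenyl}-2-oxoacetate | C/C(=C\Cc1c(OCOC)ccc(C(=O)C(=O)OCC)c1OCOC)CCCC(C)(C)O[Si](C)(C)C(C)(C)C | intermediate
13 | ethyl 2-{3-[(2E)-7-(tert-butyldimethylsilyloxy)-3,7-dimethyloct-2-en-1-yl]-2,4-bis(methoxymethoxy)phenyl}prop-2-enoate | C/C(=C\Cc1c(OCOC)ccc(C(=C)C(=O)OCC)c1OCOC)CCCC(C)(C)O[Si](C)(C)C(C)(C)C | intermediate
14 | 2-{3-[(2E)-7-(tert-butyldimethylsilyloxy)-3,7-dimethyloct-2-en-1-yl]-2,4-bis(methoxymethoxy)phenyl}prop-2-enoic acid | C/C(=C\Cc1c(OCOC)ccc(C(=C)C(=O)O)c1OCOC)CCCC(C)(C)O[Si](C)(C)C(C)(C)C | intermediate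
15 | phloroglucinol | Oc1cc(O)cc(O)c1 | starting material
16 | 3,5-bis(methoxymethoxy)phenol | COCOc1cc(O)cc(OCOC)c1 | intermediate
17 | 2-bromo-3,5-bis(methoxymethoxy)phenol | COCOc1cc(O)c(Br)c(OCOC)c1 | intermediate
18 | [2-bromo-3,5-bis(methoxymethoxy)phenoxy]trimethylsilane | COCOc1cc(O[Si](C)(C)C)c(Br)c(OCOC)c1 | intermediate
19 | lithium 3,5-bis(methoxymethoxy)-2-(trimethylsilyl)phenolate | [Li+].[O-]c1cc(OCOC)cc(OCOC)c1[Si](C)(C)C | intermediate
20 | 3,5-bis(methoxymethoxy)-2-(trimethylsilyl)phenyl trifluoromethanesulfonate | COCOc1cc(OCOC)c([Si](C)(C)C)c(OS(=O)(=O)C(F)(F)F)c1 | intermediate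
21 | 3,5-bis(methoxymethoxy)benzyne (1,2-didehydro-3,5-bis(methoxymethoxy)benzene) | COCOC1=CC#CC(OCOC)=C1 | intermediate
22 | cesium 2-(2-{3-[(2E)-7-(tert-butyldimethylsilyloxy)-3,7-dimethyloct-2-en-1-yl]-2,4-bis(methoxymethoxy)phenyl}prop-2-enoyl)-3,5-bis(methoxymethoxy)phenolate | [Cs+].[O-]c1cc(OCOC)cc(OCOC)c1C(=O)C(=C)c1ccc(OCOC)c(C/C=C(\C)CCCC(C)(C)O[Si](C)(C)C(C)(C)C)c1OCOC | intermediate
23 | rac-3-{3-[(2E)-7-(tert-butyldimethylsilyloxy)-3,7-dimethyloct-2-en-1-yl]-2,4-bis(methoxymethoxy)phenyl}-5,7-bis(methoxymethoxy)chroman-4-one | C/C(=C\Cc1c(OCOC)ccc(C2COc3cc(OCOC)cc(OCOC)c3C2=O)c1OCOC)CCCC(C)(C)O[Si](C)(C)C(C)(C)C | intermediate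
24 | rac-3-{3-[(2E)-7-(tert-butyldimethylsilyloxy)-3,7-dimethyloct-2-en-1-yl]-2,4-dihydroxyphenyl}-5,7-dihydroxychroman-4-one | C/C(=C\Cc1c(O)ccc(C2COc3cc(O)cc(O)c3C2=O)c1O)CCCC(C)(C)O[Si](C)(C)C(C)(C)C | intermediate
25 | rac-5,7-bis(tert-butyldimethylsilyloxy)-3-{2,4-bis(tert-butyldimethylsilyloxy)-3-[(2E)-7-(tert-butyldimethylsilyloxy)-3,7-dimethyloct-2-en-1-yl]phenyl}chroman-4-one | C/C(=C\Cc1c(O[Si](C)(C)C(C)(C)C)ccc(C2COc3cc(O[Si](C)(C)C(C)(C)C)cc(O[Si](C)(C)C(C)(C)C)c3C2=O)c1O[Si](C)(C)C(C)(C)C)CCCC(C)(C)O[Si](C)(C)C(C)(C)C | intermediate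
26 | potassium enolate of 25 (potassium 2H-chromen-4-olate) | C/C(=C\Cc1c(O[Si](C)(C)C(C)(C)C)ccc(C2=C([O-])c3c(O[Si](C)(C)C(C)(C)C)cc(O[Si](C)(C)C(C)(C)C)cc3OC2)c1O[Si](C)(C)C(C)(C)C)CCCC(C)(C)O[Si](C)(C)C(C)(C)C.[K+] | intermediate
27 | allyl 5,7-bis(tert-butyldimethylsilyloxy)-3-{2,4-bis(tert-butyldimethylsilyloxy)-3-[(2E)-7-(tert-butyldimethylsilyloxy)-3,7-dimethyloct-2-en-1-yl]phenyl}-2H-chromen-4-yl carbonate | C/C(=C\Cc1c(O[Si](C)(C)C(C)(C)C)ccc(C2=C(OC(=O)OCC=C)c3c(O[Si](C)(C)C(C)(C)C)cc(O[Si](C)(C)C(C)(C)C)cc3OC2)c1O[Si](C)(C)C(C)(C)C)CCCC(C)(C)O[Si](C)(C)C(C)(C)C | intermediate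
28 | (3S)-5,7-bis(tert-butyldimethylsilyloxy)-3-{2,4-bis(tert-butyldimethylsilyloxy)-3-[(2E)-7-(tert-butyldimethylsilyloxy)-3,7-dimethyloct-2-en-1-yl]phenyl}chroman-4-one | C/C(=C\Cc1c(O[Si](C)(C)C(C)(C)C)ccc([C@H]2COc3cc(O[Si](C)(C)C(C)(C)C)cc(O[Si](C)(C)C(C)(C)C)c3C2=O)c1O[Si](C)(C)C(C)(C)C)CCCC(C)(C)O[Si](C)(C)C(C)(C)C | intermediate
29 | (3S)-5,7-dihydroxy-3-{2,4-dihydroxy-3-[(2E)-7-hydroxy-3,7-dimethyloct-2-en-1-yl]phenyl}chroman-4-one | C/C(=C\Cc1c(O)ccc([C@H]2COc3cc(O)cc(O)c3C2=O)c1O)CCCC(C)(C)O | target

## Step count and risks

Total step count: 19. Longest linear sequence: 14 steps (steps 1–4, 6–9 and 14–19, from geranyl acetate 1).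

Least certain steps:

**Step 14 (key step).** The most likely failure is protonation of the aryl anion before the acyl group has moved from oxygen to carbon, which ends in O-arylation of the acid and not in insertion. Thermal oligomerisation of the acrylic acid and capture of the phenoxide by a second aryne before ring closure are further risks. Fallback: the same bonds are made stepwise, setting out from 14 and 17. Esterification of 14 with 17 (DCC, DMAP, CH2Cl2) gives 2-bromo-3,5-bis(methoxymethoxy)phenyl 2-arylprop-2-enoate F1. Bromine–lithium exchange with t-BuLi in THF at −100 °C triggers an anionic Fries-type acyl shift from oxygen to the lithiated carbon and gives the lithium acylphenoxide F2, which closes ring C by oxa-Michael addition on warming. This comes back to the route at 23.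

**Step 18.** Facial discrimination in the protonation may be insufficient, because the silyl ethers at C5 and C2' crowd the enolate and may change its preferred conformation. C-allylation of the enolate may compete, and the sense of induction is not assigned in advance (see the assumption). Fallback: setting out from 25, the potassium enolate is trapped with Me3SiCl to give the trimethylsilyl enol ether F3. F3 is protonated enantioselectively by a catalytic chiral BINOL-derived N-triflyl thiophosphoramide with phenol as the stoichiometric proton source in toluene, a known method for silyl enol ethers of 2-aryl cyclic ketones. This comes back to the route at 28.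

**Step 19.** The time needed to cleave the tertiary silyl ether may allow slow enolisation and erosion of configuration at C3, or acid-induced cyclisation of a ring B hydroxyl onto the alkene. Fallback: the silyl pattern is changed so that the last step is fast, setting out from 23. Longer treatment with aq. HCl in MeOH at 45 °C removes the tertiary silyl ether as well and gives the racemic pentaol F4. TESOTf and 2,6-lutidine give the pentakis(triethylsilyl) ether F5. KN(SiMe3)2 and allyl chloroformate give the allyl enol carbonate F6. The palladium-catalysed protonation of step 18 gives the (3S)-pentakis(triethylsilyl) ether F7, whose silyl groups all fall to HF·pyridine buffered with pyridine in THF at 0 °C. This comes back to the route at 29.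

**Step 15.** Under protic acid a ring B hydroxyl, once freed, may add to the protonated alkene (chroman formation), or cleavage of the hindered C2' acetal may be slow enough to force harsher conditions. Fallback: setting out from 23, Me3SiOTf with 2,2'-bipyridyl in MeCN at 0 °C converts aryl MOM ethers into aryl trimethylsilyl ethers without protic acid. The tetrakis(trimethylsilyl) ether F8 is hydrolysed during aqueous work-up. This comes back to the route at 24.

**Step 11.** Bromination may take place para to the hydroxyl, between the two MOM ethers, or twice. Fallback: the silicon is placed by directed metalation, setting out from 16. ClCONEt2 and K2CO3 give 3,5-bis(methoxymethoxy)phenyl diethylcarbamate F9. s-BuLi and TMEDA in THF at −78 °C lithiate the position between the carbamate and a MOM ether (the carbamate is the stronger director), and Me3SiCl gives the 2-trimethylsilyl carbamate F10. LiAlH4 in THF releases 3,5-bis(methoxymethoxy)-2-(trimethylsilyl)phenol F11, which is triflated with Tf2O and pyridine. This comes back to the route at 20 and bypasses steps 12 and 13.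

## Further compounds

F1 | step 14 | 2-bromo-3,5-bis(methoxymethoxy)phenyl 2-{3-[(2E)-7-(tert-butyldimethylsilyloxy)-3,7-dimethyloct-2-en-1-yl]-2,4-bis(methoxymethoxy)phenyl}prop-2-enoate | C/C(=C\Cc1c(OCOC)ccc(C(=C)C(=O)Oc2cc(OCOC)cc(OCOC)c2Br)c1OCOC)CCCC(C)(C)O[Si](C)(C)C(C)(C)C
F2 | step 14 | lithium 2-(2-{3-[(2E)-7-(tert-butyldimethylsilyloxy)-3,7-dimethyloct-2-en-1-yl]-2,4-bis(methoxymethoxy)phenyl}prop-2-enoyl)-3,5-bis(methoxymethoxy)phenolate | [Li+].[O-]c1cc(OCOC)cc(OCOC)c1C(=O)C(=C)c1ccc(OCOC)c(C/C=C(\C)CCCC(C)(C)O[Si](C)(C)C(C)(C)C)c1OCOC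
F3 | step 18 | trimethylsilyl enol ether of 25, {5,7-bis(tert-butyldimethylsilyloxy)-3-aryl-2H-chromen-4-yl}oxytrimethylsilane | C/C(=C\Cc1c(O[Si](C)(C)C(C)(C)C)ccc(C2=C(O[Si](C)(C)C)c3c(O[Si](C)(C)C(C)(C)C)cc(O[Si](C)(C)C(C)(C)C)cc3OC2)c1O[Si](C)(C)C(C)(C)C)CCCC(C)(C)O[Si](C)(C)C(C)(C)C
F4 | step 19 | rac-5,7-dihydroxy-3-{2,4-dihydroxy-3-[(2E)-7-hydroxy-3,7-dimethyloct-2-en-1-yl]phenyl}chroman-4-one | C/C(=C\Cc1c(O)ccc(C2COc3cc(O)cc(O)c3C2=O)c1O)CCCC(C)(C)O
F5 | step 19 | rac-5,7-bis(triethylsilyloxy)-3-{2,4-bis(triethylsilyloxy)-3-[(2E)-3,7-dimethyl-7-(triethylsilyloxy)oct-2-en-1-yl]phenyl}chroman-4-one | C/C(=C\Cc1c(O[Si](CC)(CC)CC)ccc(C2COc3cc(O[Si](CC)(CC)CC)cc(O[Si](CC)(CC)CC)c3C2=O)c1O[Si](CC)(CC)CC)CCCC(C)(C)O[Si](CC)(CC)CC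
F6 | step 19 | allyl 5,7-bis(triethylsilyloxy)-3-{2,4-bis(triethylsilyloxy)-3-[(2E)-3,7-dimethyl-7-(triethylsilyloxy)oct-2-en-1-yl]phenyl}-2H-chromen-4-yl carbonate | C/C(=C\Cc1c(O[Si](CC)(CC)CC)ccc(C2=C(OC(=O)OCC=C)c3c(O[Si](CC)(CC)CC)cc(O[Si](CC)(CC)CC)cc3OC2)c1O[Si](CC)(CC)CC)CCCC(C)(C)O[Si](CC)(CC)CC
F7 | step 19 | (3S)-5,7-bis(triethylsilyloxy)-3-{2,4-bis(triethylsilyloxy)-3-[(2E)-3,7-dimethyl-7-(triethylsilyloxy)oct-2-en-1-yl]phenyl}chroman-4-one | C/C(=C\Cc1c(O[Si](CC)(CC)CC)ccc([C@H]2COc3cc(O[Si](CC)(CC)CC)cc(O[Si](CC)(CC)CC)c3C2=O)c1O[Si](CC)(CC)CC)CCCC(C)(C)O[Si](CC)(CC)CC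
F8 | step 15 | rac-3-{3-[(2E)-7-(tert-butyldimethylsilyloxy)-3,7-dimethyloct-2-en-1-yl]-2,4-bis(trimethylsilyloxy)phenyl}-5,7-bis(trimethylsilyloxy)chroman-4-one | C/C(=C\Cc1c(O[Si](C)(C)C)ccc(C2COc3cc(O[Si](C)(C)C)cc(O[Si](C)(C)C)c3C2=O)c1O[Si](C)(C)C)CCCC(C)(C)O[Si](C)(C)C(C)(C)C
F9 | step 11 | 3,5-bis(methoxymethoxy)phenyl diethylcarbamate | CCN(CC)C(=O)Oc1cc(OCOC)cc(OCOC)c1
F10 | step 11 | 3,5-bis(methoxymethoxy)-2-(trimethylsilyl)phenyl diethylcarbamate | CCN(CC)C(=O)Oc1cc(OCOC)cc(OCOC)c1[Si](C)(C)C
F11 | step 11 | 3,5-bis(methoxymethoxy)-2-(trimethylsilyl)phenol | COCOc1cc(O)c([Si](C)(C)C)c(OCOC)c1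
A1 | alternative 1 | 5,7-bis(tert-butyldimethylsilyloxy)-3-{2-hydroxy-3-[(2E)-3,7-dimethyl-7-(triethylsilyloxy)oct-2-en-1-yl]-4-(triisopropylsilyloxy)phenyl}-4H-chromen-4-one | C/C(=C\Cc1c(O[Si](C(C)C)(C(C)C)C(C)C)ccc(-c2coc3cc(O[Si](C)(C)C(C)(C)C)cc(O[Si](C)(C)C(C)(C)C)c3c2=O)c1O)CCCC(C)(C)O[Si](CC)(CC)CC
A2 | alternative 1 | (3E)-1-diazo-4-[5,7-bis(tert-butyldimethylsilyloxy)-4-oxo-4H-chromen-3-yl]but-3-en-2-one | [N-]=[N+]=CC(=O)/C=C/c1coc2cc(O[Si](C)(C)C(C)(C)C)cc(O[Si](C)(C)C(C)(C)C)c2c1=O
A3 | alternative 1 | triisopropyl{[(4E)-5,9-dimethyl-9-(triethylsilyloxy)dec-4-en-1-yn-1-yl]oxy}silane | C/C(=C\CC#CO[Si](C(C)C)(C(C)C)C(C)C)CCCC(C)(C)O[Si](CC)(CC)CC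
A4 | alternative 2 | methyl 3-[(2E)-7-hydroxy-3,7-dimethyloct-2-en-1-yl]-2,4-dioxocyclohexane-1-carboxylate | C/C(=C\CC1C(=O)CCC(C(=O)OC)C1=O)CCCC(C)(C)O
A5 | alternative 2 | methyl (6E)-11-hydroxy-7,11-dimethyl-3-oxododec-6-enoate | C/C(=C\CCC(=O)CC(=O)OC)CCCC(C)(C)O
A6 | alternative 2 | methyl acrylate | C=CC(=O)OC
A7 | alternative 3 | (3S)-5,7-bis(tert-butyldimethylsilyloxy)-3-{2,4-bis(tert-butyldimethylsilyloxy)-3-[(2E)-3,7-dimethyl-7-(triethylsilyloxy)oct-2-en-1-yl]phenyl}chroman-4-one | C/C(=C\Cc1c(O[Si](C)(C)C(C)(C)C)ccc([C@H]2COc3cc(O[Si](C)(C)C(C)(C)C)cc(O[Si](C)(C)C(C)(C)C)c3C2=O)c1O[Si](C)(C)C(C)(C)C)CCCC(C)(C)O[Si](CC)(CC)CC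
A8 | alternative 3 | 2-(2-chloro-2-{2,4-bis(tert-butyldimethylsilyloxy)-3-[(2E)-3,7-dimethyl-7-(triethylsilyloxy)oct-2-en-1-yl]phenyl}ethoxy)-4,6-bis(tert-butyldimethylsilyloxy)benzoyl chloride, racemic | C/C(=C\Cc1c(O[Si](C)(C)C(C)(C)C)ccc(C(Cl)COc2cc(O[Si](C)(C)C(C)(C)C)cc(O[Si](C)(C)C(C)(C)C)c2C(=O)Cl)c1O[Si](C)(C)C(C)(C)C)CCCC(C)(C)O[Si](CC)(CC)CC
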